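**Retrosynthetic overview**
- The (E)-enyne is made last from a C6 allyl group: cross-metathesis to the enal, then one-carbon Colvin homologation.
- Ring B (oxocane) comes from a bridged eight-membered lactone: C12–Br by enolate bromination, C13–Et by reductive acetylation and ethyl transfer; the O(7)–C13 bond is made by macrolactonisation.
- Ring A (tetrahydropyran) comes from an Achmatowicz pyranone: C6 allyl by trans C-glycosylation, C7–O by conjugate borylation/oxidation, C9–Br by ketone reduction and SN2 bromination.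
- Key C–C bond C10–C11: enantioselective addition of an ester homoenolate (β-zincio propanoate) to furfural, joining the aldehyde carbon to the β-carbon of an acrylate equivalent.
- Ring order: A first (step 2), then B (step 10).

Assumption: the SMILES is taken as drawn, i.e. (6R,7S,9S,10R,12S,13R) in chain numbering C1 (alkyne CH) to C15 (ethyl CH3), with ring A = the tetrahydropyran O(6,10) and ring B = the oxocane O(7,13).

**Route**

Step 1
Reactants: 1 furfural; 2 tert-butyl 3-iodopropanoate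
Product: 4 tert-butyl (4R)-4-(furan-2-yl)-4-hydroxybutanoate, via zinc homoenolate 3 (not isolated)
Conditions: 2 (2.4 equiv), Et2Zn, neat, 50 °C, then evaporate; Ti(OiPr)4 (2 equiv), (1S,2S)-N,N'-bis(trifluoromethylsulfonyl)cyclohexane-1,2-diamine (8 mol %), toluene, −20 °C, then 1; aq NH4Cl
Reagents that add atoms: diethylzinc CC[Zn]CC (zinc of 3 only)
Why: Proposed new method: iodine–zinc exchange gives the β-zincio ester (a homoenolate, d3 synthon), whose alkyl group is passed to the chiral titanium bis(sulfonamide) complex and added to the Re face of furfural, so that two normally electrophilic carbons (aldehyde carbon C10 and the acrylate-type β-carbon C11) are joined and C10 is set as R in one step; the closest known chemistry is the Ti(OiPr)4/bis(triflamide)-catalysed enantioselective addition of ester-bearing dialkylzincs to aldehydes and the Nakamura–Kuwajima zinc and titanium homoenolate additions.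

Step 2
Reactants: 4 tert-butyl (4R)-4-(furan-2-yl)-4-hydroxybutanoate
Product: 5 tert-butyl 3-[(2R)-6-hydroxy-3-oxo-3,6-dihydro-2H-pyran-2-yl]propanoate
Conditions: N-bromosuccinimide (1.05 equiv), NaHCO3, THF/H2O 4:1, 0 °C
Reagents that add atoms: water O
Why: Achmatowicz rearrangement, in which bromonium-induced oxidative opening of the 2-furylcarbinol to the cis-enedione and recyclisation of the C10 hydroxyl onto the C6 aldehyde forms ring A as a pyranone lactol with C10 untouched.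

Step 3
Reactants: 5 tert-butyl 3-[(2R)-6-hydroxy-3-oxo-3,6-dihydro-2H-pyran-2-yl]propanoate
Product: 6 tert-butyl 3-[(2R)-6-acetoxy-3-oxo-3,6-dihydro-2H-pyran-2-yl]propanoate
Conditions: Ac2O, pyridine, DMAP (cat), CH2Cl2, 0 °C
Reagents that add atoms: acetic anhydride CC(=O)OC(C)=O
Why: DMAP-catalysed acylation turns the lactol hydroxyl into a leaving group for C-glycosylation, and the anomeric mixture is of no consequence because C6 is ionised next.

Step 4
Reactants: 6 tert-butyl 3-[(2R)-6-acetoxy-3-oxo-3,6-dihydro-2H-pyran-2-yl]propanoate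
Product: 7 tert-butyl 3-[(2R,6R)-3-oxo-6-(prop-2-en-1-yl)-3,6-dihydro-2H-pyran-2-yl]propanoate
Conditions: allylSiMe3 (3 equiv), BF3·OEt2 (1.2 equiv), CH2Cl2, −78 to −40 °C
Reagents that add atoms: allyltrimethylsilane C=CC[Si](C)(C)C
Why: Hosomi–Sakurai C-glycosylation, in which BF3 ionises the acetate to a cyclic oxocarbenium ion that the allylsilane attacks axially and anti to the C10 side chain, giving the 2,6-trans dihydropyranone and setting C6 as R.

Step 5
Reactants: 7 tert-butyl 3-[(2R,6R)-3-oxo-6-(prop-2-en-1-yl)-3,6-dihydro-2H-pyran-2-yl]propanoate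
Product: 9 tert-butyl 3-[(2R,5S,6R)-5-hydroxy-3-oxo-6-(prop-2-en-1-yl)oxan-2-yl]propanoate, via β-boryl ketone 8 (not isolated)
Conditions: B2pin2 (1.1 equiv), CuCl (3 mol %), NaOtBu (6 mol %), DPEphos (3 mol %), MeOH (2 equiv), THF, rt; then NaBO3·4H2O, THF/H2O, 0 °C
Reagents that add atoms: bis(pinacolato)diboron CC1(C)OB(OC1(C)C)B1OC(C)(C)C(C)(C)O1 (boryl group of 8 only); sodium perborate tetrahydrate [Na+].[O-]OB=O.O.O.O.O (oxygen on C7)
Why: copper-catalysed conjugate borylation delivers the boryl group to C7 anti to the pseudo-axial C6 allyl group under nearly neutral conditions that spare the epimerisable C10, and stereoretentive C–B oxidation gives the C7 hydroxyl trans to C6 and cis to the C10 chain (C7 = S).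

Step 6
Reactants: 9 tert-butyl 3-[(2R,5S,6R)-5-hydroxy-3-oxo-6-(prop-2-en-1-yl)oxan-2-yl]propanoate
Product: 10 tert-butyl 3-[(2R,5S,6R)-5-{[tert-butyl(dimethyl)silyl]oxy}-3-oxo-6-(prop-2-en-1-yl)oxan-2-yl]propanoate
Conditions: tBuMe2SiOTf (1.1 equiv), 2,6-lutidine, CH2Cl2, −78 °C
Reagents that add atoms: tert-butyldimethylsilyl triflate CC(C)(C)[Si](C)(C)OS(=O)(=O)C(F)(F)F
Why: silyl triflate/lutidine silylation protects the β-hydroxy ketone without base-induced elimination and keeps the C7 oxygen apart from the C9 oxygen that is made next.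

Step 7
Reactants: 10 tert-butyl 3-[(2R,5S,6R)-5-{[tert-butyl(dimethyl)silyl]oxy}-3-oxo-6-(prop-2-en-1-yl)oxan-2-yl]propanoate
Product: 11 tert-butyl 3-[(2R,3R,5S,6R)-5-{[tert-butyl(dimethyl)silyl]oxy}-3-hydroxy-6-(prop-2-en-1-yl)oxan-2-yl]propanoate
Conditions: NaBH4, MeOH, −40 °C
Reagents that add atoms: none
Why: borohydride reduction with hydride delivered to the ring face opposite both the C10 chain and the C7 silyloxy group (axial attack on the chair that carries the C10 chain axial) gives the C9 alcohol cis to both neighbours (C9 = R), the correct epimer for inversion.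

Step 8
Reactants: 11 tert-butyl 3-[(2R,3R,5S,6R)-5-{[tert-butyl(dimethyl)silyl]oxy}-3-hydroxy-6-(prop-2-en-1-yl)oxan-2-yl]propanoate
Product: 12 tert-butyl 3-[(2R,3S,5S,6R)-3-bromo-5-{[tert-butyl(dimethyl)silyl]oxy}-6-(prop-2-en-1-yl)oxan-2-yl]propanoate
Conditions: CBr4, P(n-C8H17)3, toluene, 70 °C
Reagents that add atoms: carbon tetrabromide BrC(Br)(Br)Br
Why: Appel-type bromination, in which bromide displaces the oxyphosphonium group by SN2 with inversion, gives the axial C9 bromide trans to the C10 chain (C9 = S), the usual way to trans-2-alkyl-3-bromo oxacycles.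

Step 9
Reactants: 12 tert-butyl 3-[(2R,3S,5S,6R)-3-bromo-5-{[tert-butyl(dimethyl)silyl]oxy}-6-(prop-2-en-1-yl)oxan-2-yl]propanoate
Product: 13 3-[(2R,3S,5S,6R)-3-bromo-5-hydroxy-6-(prop-2-en-1-yl)oxan-2-yl]propanoic acid
Conditions: CF3CO2H/CH2Cl2 1:1, H2O (5 equiv), 0 °C to rt
Reagents that add atoms: none
Why: acidolysis removes the tert-butyl ester (as isobutene) and the silyl ether in one operation and leaves the secondary bromide and the allyl group untouched.

Step 10
Reactants: 13 3-[(2R,3S,5S,6R)-3-bromo-5-hydroxy-6-(prop-2-en-1-yl)oxan-2-yl]propanoic acid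
Product: 14 (1S,6R,8R,10S)-10-bromo-8-(prop-2-en-1-yl)-2,7-dioxabicyclo[4.2.2]decan-3-one
Conditions: 2-methyl-6-nitrobenzoic anhydride (1.5 equiv), DMAP (6 equiv), CH2Cl2, rt, syringe-pump addition of 13 to 2 mM
Reagents that add atoms: none
Why: Shiina macrolactonisation acylates the C7 hydroxyl with the C13 acid, which sit cis on ring A, and closes ring B as a bridged eight-membered lactone under high dilution without forming a new stereocentre, fast mixed-anhydride formation outrunning displacement of the C9 bromide by the carboxylate.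

Step 11
Reactants: 14 (1S,6R,8R,10S)-10-bromo-8-(prop-2-en-1-yl)-2,7-dioxabicyclo[4.2.2]decan-3-one
Product: 16 (1S,4S,6R,8R,10S)-4,10-dibromo-8-(prop-2-en-1-yl)-2,7-dioxabicyclo[4.2.2]decan-3-one, via lithium enolate 15 (not isolated)
Conditions: LiN(iPr)2, THF, −78 °C; then BrCCl2CCl2Br, −78 °C
Reagents that add atoms: lithium diisopropylamide [Li]N(C(C)C)C(C)C (lithium of 15 only); 1,2-dibromotetrachloroethane ClC(Cl)(Br)C(Cl)(Cl)Br
Why: kinetic lactone enolate formation and electrophilic bromination, in which the bromine donor reaches C12 from the enolate face that lies syn to the ring-A oxygen and not to the C8–C9 bridge, sets C12 as S.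

Step 12
Reactants: 16 (1S,4S,6R,8R,10S)-4,10-dibromo-8-(prop-2-en-1-yl)-2,7-dioxabicyclo[4.2.2]decan-3-one
Product: 18 (1S,4S,6R,8R,10S)-4,10-dibromo-8-(prop-2-en-1-yl)-2,7-dioxabicyclo[4.2.2]decan-3-yl acetate, via aluminium lactolate 17 (not isolated)
Conditions: iBu2AlH, CH2Cl2, −78 °C; then pyridine, DMAP, Ac2O, −78 to −20 °C
Reagents that add atoms: diisobutylaluminium hydride CC(C)C[AlH]CC(C)C (aluminium of 17 only); acetic anhydride CC(=O)OC(C)=O
Why: Rychnovsky reductive acetylation traps the tetrahedral aluminium lactolate formed at −78 °C as the α-acetoxy ether, which keeps ring B closed and holds C13 at the acetal oxidation level (both C13 epimers serve).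

Step 13
Reactants: 18 (1S,4S,6R,8R,10S)-4,10-dibromo-8-(prop-2-en-1-yl)-2,7-dioxabicyclo[4.2.2]decan-3-yl acetate
Product: 19 (1S,3R,4S,6R,8R,10S)-4,10-dibromo-3-ethyl-8-(prop-2-en-1-yl)-2,7-dioxabicyclo[4.2.2]decane
Conditions: Et2Zn (3 equiv), Me3SiOTf (0.3 equiv), CH2Cl2, −78 to −20 °C
Reagents that add atoms: diethylzinc CC[Zn]CC
Why: Lewis acid ionisation of the α-acetoxy ether gives the endocyclic oxocarbenium ion, to which diethylzinc transfers ethyl anti to the neighbouring C12 bromide (1,2-trans addition as in C-glycosylation of 2-halo glycosyl donors), setting C13 as R.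

Step 14
Reactants: 19 (1S,3R,4S,6R,8R,10S)-4,10-dibromo-3-ethyl-8-(prop-2-en-1-yl)-2,7-dioxabicyclo[4.2.2]decane
Product: 20 (2E)-4-[(1S,3R,4S,6R,8R,10S)-4,10-dibromo-3-ethyl-2,7-dioxabicyclo[4.2.2]decan-8-yl]but-2-enal
Conditions: crotonaldehyde (10 equiv), second-generation Grubbs catalyst RuCl2(=CHPh)(SIMes)(PCy3) (5 mol %), CH2Cl2, 40 °C
Reagents that add atoms: crotonaldehyde C/C=C/C=O
Why: olefin cross-metathesis of the only terminal alkene with excess enal gives the (E)-enal under thermodynamic control and releases propene.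

Step 15
Reactants: 20 (2E)-4-[(1S,3R,4S,6R,8R,10S)-4,10-dibromo-3-ethyl-2,7-dioxabicyclo[4.2.2]decan-8-yl]but-2-enal
Product: 21 (1S,3R,4S,6R,8R,10S)-4,10-dibromo-3-ethyl-8-[(2E)-pent-2-en-4-yn-1-yl]-2,7-dioxabicyclo[4.2.2]decane
Conditions: Me3SiCHN2, LiN(iPr)2, THF, −78 °C to rt
Reagents that add atoms: trimethylsilyldiazomethane C[Si](C)(C)C=[N+]=[N-]
Why: Colvin rearrangement, in which lithiated trimethylsilyldiazomethane adds to the aldehyde, silanolate is lost and the alkylidene carbene undergoes a 1,2-hydride shift, turns the enal into the terminal (E)-enyne at −78 °C without touching the alkene geometry or the two secondary bromides.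

**Compound list**

1 | furfural (furan-2-carbaldehyde) | O=Cc1ccco1 | starting material
2 | tert-butyl 3-iodopropanoate | CC(C)(C)OC(=O)CCI | starting material
3 | bis(3-tert-butoxy-3-oxopropyl)zinc (zinc homoenolate) | CC(C)(C)OC(=O)CC[Zn]CCC(=O)OC(C)(C)C | intermediate
4 | tert-butyl (4R)-4-(furan-2-yl)-4-hydroxybutanoate | CC(C)(C)OC(=O)CC[C@@H](O)c1ccco1 | intermediate
5 | tert-butyl 3-[(2R)-6-hydroxy-3-oxo-3,6-dihydro-2H-pyran-2-yl]propanoate (both C6 anomers) | OC1O[C@H](CCC(=O)OC(C)(C)C)C(=O)C=C1 | intermediate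
6 | tert-butyl 3-[(2R)-6-acetoxy-3-oxo-3,6-dihydro-2H-pyran-2-yl]propanoate (both C6 anomers) | CC(=O)OC1O[C@H](CCC(=O)OC(C)(C)C)C(=O)C=C1 | intermediate
7 | tert-butyl 3-[(2R,6R)-3-oxo-6-(prop-2-en-1-yl)-3,6-dihydro-2H-pyran-2-yl]propanoate (2,6-trans) | C=CC[C@H]1O[C@H](CCC(=O)OC(C)(C)C)C(=O)C=C1 | intermediate
8 | tert-butyl 3-[(2R,5S,6R)-3-oxo-6-(prop-2-en-1-yl)-5-(4,4,5,5-tetramethyl-1,3,2-dioxaborolan-2-yl)oxan-2-yl]propanoate | C=CC[C@H]1O[C@H](CCC(=O)OC(C)(C)C)C(=O)C[C@@H]1B1OC(C)(C)C(C)(C)O1 | intermediate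
9 | tert-butyl 3-[(2R,5S,6R)-5-hydroxy-3-oxo-6-(prop-2-en-1-yl)oxan-2-yl]propanoate | C=CC[C@H]1O[C@H](CCC(=O)OC(C)(C)C)C(=O)C[C@@H]1O | intermediate
10 | tert-butyl 3-[(2R,5S,6R)-5-{[tert-butyl(dimethyl)silyl]oxy}-3-oxo-6-(prop-2-en-1-yl)oxan-2-yl]propanoate | C=CC[C@H]1O[C@H](CCC(=O)OC(C)(C)C)C(=O)C[C@@H]1O[Si](C)(C)C(C)(C)C | intermediate
11 | tert-butyl 3-[(2R,3R,5S,6R)-5-{[tert-butyl(dimethyl)silyl]oxy}-3-hydroxy-6-(prop-2-en-1-yl)oxan-2-yl]propanoate | C=CC[C@H]1O[C@H](CCC(=O)OC(C)(C)C)[C@H](O)C[C@@H]1O[Si](C)(C)C(C)(C)C | intermediate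
12 | tert-butyl 3-[(2R,3S,5S,6R)-3-bromo-5-{[tert-butyl(dimethyl)silyl]oxy}-6-(prop-2-en-1-yl)oxan-2-yl]propanoate | C=CC[C@H]1O[C@H](CCC(=O)OC(C)(C)C)[C@@H](Br)C[C@@H]1O[Si](C)(C)C(C)(C)C | intermediate
13 | 3-[(2R,3S,5S,6R)-3-bromo-5-hydroxy-6-(prop-2-en-1-yl)oxan-2-yl]propanoic acid | C=CC[C@H]1O[C@H](CCC(=O)O)[C@@H](Br)C[C@@H]1O | intermediate
14 | (1S,6R,8R,10S)-10-bromo-8-(prop-2-en-1-yl)-2,7-dioxabicyclo[4.2.2]decan-3-one | C=CC[C@H]1O[C@@H]2CCC(=O)O[C@H]1C[C@@H]2Br | intermediate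
15 | lithium (1S,6R,8R,10S)-10-bromo-8-(prop-2-en-1-yl)-2,7-dioxabicyclo[4.2.2]dec-3-en-3-olate (lithium enolate of 14) | C=CC[C@H]1O[C@@H]2CC=C(O[Li])O[C@H]1C[C@@H]2Br | intermediate
16 | (1S,4S,6R,8R,10S)-4,10-dibromo-8-(prop-2-en-1-yl)-2,7-dioxabicyclo[4.2.2]decan-3-one | C=CC[C@H]1O[C@@H]2C[C@H](Br)C(=O)O[C@H]1C[C@@H]2Br | intermediate
17 | diisobutylaluminium lactolate of 16 (C3 O-aluminated lactol) | C=CC[C@H]1O[C@@H]2C[C@H](Br)C(O[Al](CC(C)C)CC(C)C)O[C@H]1C[C@@H]2Br | intermediate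
18 | (1S,4S,6R,8R,10S)-4,10-dibromo-8-(prop-2-en-1-yl)-2,7-dioxabicyclo[4.2.2]decan-3-yl acetate (both C3 epimers) | C=CC[C@H]1O[C@@H]2C[C@H](Br)C(OC(C)=O)O[C@H]1C[C@@H]2Br | intermediate
19 | (1S,3R,4S,6R,8R,10S)-4,10-dibromo-3-ethyl-8-(prop-2-en-1-yl)-2,7-dioxabicyclo[4.2.2]decane | C=CC[C@H]1O[C@@H]2C[C@H](Br)[C@@H](CC)O[C@H]1C[C@@H]2Br | intermediate
20 | (2E)-4-[(1S,3R,4S,6R,8R,10S)-4,10-dibromo-3-ethyl-2,7-dioxabicyclo[4.2.2]decan-8-yl]but-2-enal | O=C/C=C/C[C@H]1O[C@@H]2C[C@H](Br)[C@@H](CC)O[C@H]1C[C@@H]2Br | intermediate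
21 | (1S,3R,4S,6R,8R,10S)-4,10-dibromo-3-ethyl-8-[(2E)-pent-2-en-4-yn-1-yl]-2,7-dioxabicyclo[4.2.2]decane | C#C/C=C/C[C@H]1O[C@@H]2C[C@H](Br)[C@@H](CC)O[C@H]1C[C@@H]2Br | target

**Step count**

Total steps: 15. Longest linear sequence: 15 (furfural 1 to target 21).

**Steps most likely to fail, with fallbacks**

Step 1 (enantioselective homoenolate addition). The chelated β-zincio ester may transfer slowly or with low ee. The fallback sets out from 1 and still forms C10–C11 by umpolung. A thiazolium-catalysed Stetter reaction of furfural with tert-butyl acrylate (3-benzyl-5-(2-hydroxyethyl)-4-methylthiazolium chloride, Et3N, dioxane, 80 °C) gives tert-butyl 4-(furan-2-yl)-4-oxobutanoate F1. Transfer hydrogenation with RuCl(p-cymene)[(R,R)-TsDPEN] in HCO2H/Et3N then reduces the furyl ketone to the (R)-alcohol, and the route is rejoined at 4.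

Step 10 (bridged eight-membered lactonisation). Ring A must adopt a boat, and oligomerisation or displacement of the C9 bromide by the carboxylate can compete. The fallback sets out from 9 and closes ring B while C9 is still a ketone, where the ring flexes more easily.
- CF3CO2H/CH2Cl2 cleaves the ester to 3-[(2R,5S,6R)-5-hydroxy-3-oxo-6-(prop-2-en-1-yl)oxan-2-yl]propanoic acid F2.
- The same anhydride/DMAP conditions give (1S,6R,8R)-8-(prop-2-en-1-yl)-2,7-dioxabicyclo[4.2.2]decane-3,10-dione F3.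
- NaBH4 at −78 °C, with hydride expected to approach C9 from the side of the ring-A oxygen, gives (1S,6R,8R,10R)-10-hydroxy-8-(prop-2-en-1-yl)-2,7-dioxabicyclo[4.2.2]decan-3-one F4.
- CBr4/P(n-C8H17)3 inverts C9 and the route is rejoined at 14.

Step 11 (face selectivity of the enolate bromination). The two enolate faces differ only modestly, so the C12 epimer may form. The fallback sets out from 14 and uses that same facial preference in the opposite sense. LiN(iPr)2 followed by 2-(phenylsulfonyl)-3-phenyloxaziridine (Davis hydroxylation) gives (1S,4R,6R,8R,10S)-10-bromo-4-hydroxy-8-(prop-2-en-1-yl)-2,7-dioxabicyclo[4.2.2]decan-3-one F5. SN2 bromination with CBr4/P(n-C8H17)3 then inverts C12, and the route is rejoined at 16.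

**Further compounds**

F1 | step 1 | tert-butyl 4-(furan-2-yl)-4-oxobutanoate | CC(C)(C)OC(=O)CCC(=O)c1ccco1
F2 | step 10 | 3-[(2R,5S,6R)-5-hydroxy-3-oxo-6-(prop-2-en-1-yl)oxan-2-yl]propanoic acid | C=CC[C@H]1O[C@H](CCC(=O)O)C(=O)C[C@@H]1O
F3 | step 10 | (1S,6R,8R)-8-(prop-2-en-1-yl)-2,7-dioxabicyclo[4.2.2]decane-3,10-dione | C=CC[C@H]1O[C@@H]2CCC(=O)O[C@H]1CC2=O
F4 | step 10 | (1S,6R,8R,10R)-10-hydroxy-8-(prop-2-en-1-yl)-2,7-dioxabicyclo[4.2.2]decan-3-one | C=CC[C@H]1O[C@@H]2CCC(=O)O[C@H]1C[C@H]2O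
F5 | step 11 | (1S,4R,6R,8R,10S)-10-bromo-4-hydroxy-8-(prop-2-en-1-yl)-2,7-dioxabicyclo[4.2.2]decan-3-one | C=CC[C@H]1O[C@@H]2C[C@@H](O)C(=O)O[C@H]1C[C@@H]2Br
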